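**Retrosynthetic overview**
1. Target 15 ⇒ tetra-O-methyl γ-keto ester 13. The furan ring (O1–C2 bond) is closed last, by global O-demethylation and cyclodehydration; both benzene rings are bought.
2. 13 ⇒ diarylmethyl cation equivalent 11 (from carbinol 9) plus the Breslow acyl anion equivalent of methyl 4-oxobutanoate 10. This makes the C2–C3 bond from two carbons that are both normally electrophilic.
3. 9 ⇒ aryllithium from bromide 6 (ring A) plus aldehyde 5 (ring B). This makes the C3–C3a bond, with ring A regiochemistry fixed by the bromide.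
4. 5 ⇒ commercial aldehyde 1 by directed ortho-methylation.

Assumption: the target has no stereocentre and its SMILES gives no axial descriptor, so it is made as the single constitution shown; 9 and 13 are racemic and their stereocentre is destroyed in step 4.

**Step 1**
Reactants: 1 3,5-dimethoxy-4-methylbenzaldehyde
Product: 5 3,5-dimethoxy-2,4-dimethylbenzaldehyde, via lithium amino alkoxide 2 (not isolated), via ortho-lithiated amino alkoxide 3 (not isolated), via methylated amino alkoxide 4 (not isolated)
Conditions: LiN(Me)CH2CH2NMe2 (from MeNHCH2CH2NMe2 + n-BuLi, 1.1 equiv), THF, −20 °C; n-BuLi (3 equiv), −20 °C, 24 h; MeI (6 equiv), −78 °C → rt; H2O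
Reagents that add atoms: iodomethane, CI
Why: Comins α-amino alkoxide directed ortho-lithiation, in which the in-situ hemiaminal alkoxide masks the aldehyde and, together with the neighbouring methoxy group, directs n-BuLi to C2 (C2 and C6 are equivalent, and no other ring hydrogen exists), so that MeI quench and aqueous hydrolysis return the ortho-methylated aldehyde; no stereocentre is present in the product.

**Step 2**
Reactants: 5 3,5-dimethoxy-2,4-dimethylbenzaldehyde; 6 2-bromo-1,5-dimethoxy-3-methylbenzene
Product: 9 (2,4-dimethoxy-6-methylphenyl)(3,5-dimethoxy-2,4-dimethylphenyl)methanol (racemic), via aryllithium 7 (not isolated), via lithium alkoxide 8 (not isolated)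
Conditions: 6 (1.1 equiv), n-BuLi (1.1 equiv), THF, −78 °C, 30 min; then 5, −78 → 0 °C; H2O
Reagents that add atoms: none
Why: Bromine–lithium exchange places the nucleophilic carbon of ring A unambiguously between OMe and CH3, and 1,2-addition of the aryllithium to the aldehyde gives the benzhydrol, whose new stereocentre is formed racemic and is removed later.

**Step 3**
Reactants: 9 (2,4-dimethoxy-6-methylphenyl)(3,5-dimethoxy-2,4-dimethylphenyl)methanol; 10 methyl 4-oxobutanoate
Product: 13 methyl 5-(2,4-dimethoxy-6-methylphenyl)-5-(3,5-dimethoxy-2,4-dimethylphenyl)-4-oxopentanoate (racemic), via benzhydryl chloride 11 (not isolated), via Breslow intermediate 12 (not isolated)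
Conditions: AcCl, CH2Cl2, 0 °C → rt, evaporate (toluene chase); then slow addition of 11 to 10 (1.5 equiv), 3-benzyl-4-methylthiazolium chloride (20 mol %), Cs2CO3 (1.3 equiv), THF, 50 °C
Reagents that add atoms: none
Why: Proposed new method: the thiazol-2-ylidene adds reversibly to aldehyde 10 to give the enaminol 12 (an acyl anion equivalent), whose nucleophilic carbon captures the strongly stabilised 2,4-dimethoxybenzhydryl cation formed by ionisation of chloride 11 (SN1), and collapse of the adduct releases ketone 13 and the carbene, while reversible acyloin self-condensation of 10 feeds back into 12; the closest known reaction types are the carbene-catalysed nucleophilic acylation of diarylbromomethanes by aromatic aldehydes and the Stetter-type acylation of quinone methides; the new stereocentre is formed racemic.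

**Step 4**
Reactants: 13 methyl 5-(2,4-dimethoxy-6-methylphenyl)-5-(3,5-dimethoxy-2,4-dimethylphenyl)-4-oxopentanoate
Product: 15 talarominine A, via tetraphenol keto ester 14 (not isolated)
Conditions: BBr3 (8 equiv), CH2Cl2, −78 → 0 °C; MeOH quench, 0 °C → 40 °C; H2O
Reagents that add atoms: none
Why: BBr3 cleaves the four aryl methyl ethers far faster than the aliphatic methyl ester at low temperature (Lewis acid ether cleavage), and the freed 2-hydroxyl of ring A adds to the ketone and the hemiketal dehydrates under the acidic quench (cyclodehydration to the benzofuran), which turns the racemic carbon into sp2 C3 so that no stereocentre remains.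

**Compound list**
1 | 3,5-dimethoxy-4-methylbenzaldehyde | COc1cc(C=O)cc(OC)c1C | starting material
2 | lithium (3,5-dimethoxy-4-methylphenyl){[2-(dimethylamino)ethyl](methyl)amino}methanolate (racemic) | [Li]OC(N(C)CCN(C)C)c1cc(OC)c(C)c(OC)c1 | intermediate
3 | lithium {[2-(dimethylamino)ethyl](methyl)amino}(2-lithio-3,5-dimethoxy-4-methylphenyl)methanolate (racemic) | [Li]OC(N(C)CCN(C)C)c1cc(OC)c(C)c(OC)c1[Li] | intermediate
4 | lithium (3,5-dimethoxy-2,4-dimethylphenyl){[2-(dimethylamino)ethyl](methyl)amino}methanolate (racemic) | [Li]OC(N(C)CCN(C)C)c1cc(OC)c(C)c(OC)c1C | intermediate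
5 | 3,5-dimethoxy-2,4-dimethylbenzaldehyde | COc1cc(C=O)c(C)c(OC)c1C | intermediate
6 | 2-bromo-1,5-dimethoxy-3-methylbenzene | COc1cc(C)c(Br)c(OC)c1 | starting material
7 | (2,4-dimethoxy-6-methylphenyl)lithium | [Li]c1c(C)cc(OC)cc1OC | intermediate
8 | lithium (2,4-dimethoxy-6-methylphenyl)(3,5-dimethoxy-2,4-dimethylphenyl)methanolate (racemic) | [Li]OC(c1c(C)cc(OC)cc1OC)c1cc(OC)c(C)c(OC)c1C | intermediate
9 | (2,4-dimethoxy-6-methylphenyl)(3,5-dimethoxy-2,4-dimethylphenyl)methanol (racemic) | OC(c1c(C)cc(OC)cc1OC)c1cc(OC)c(C)c(OC)c1C | intermediate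
10 | methyl 4-oxobutanoate | COC(=O)CCC=O | starting material
11 | 2-[chloro(3,5-dimethoxy-2,4-dimethylphenyl)methyl]-1,5-dimethoxy-3-methylbenzene (racemic) | ClC(c1c(C)cc(OC)cc1OC)c1cc(OC)c(C)c(OC)c1C | intermediate
12 | methyl 4-(3-benzyl-4-methyl-1,3-thiazol-2(3H)-ylidene)-4-hydroxybutanoate | COC(=O)CCC(O)=C1SC=C(C)N1Cc1ccccc1 | intermediate
13 | methyl 5-(2,4-dimethoxy-6-methylphenyl)-5-(3,5-dimethoxy-2,4-dimethylphenyl)-4-oxopentanoate (racemic) | COC(=O)CCC(=O)C(c1c(C)cc(OC)cc1OC)c1cc(OC)c(C)c(OC)c1C | intermediate
14 | methyl 5-(2,4-dihydroxy-6-methylphenyl)-5-(3,5-dihydroxy-2,4-dimethylphenyl)-4-oxopentanoate (racemic) | COC(=O)CCC(=O)C(c1c(C)cc(O)cc1O)c1cc(O)c(C)c(O)c1C | intermediate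
15 | talarominine A, methyl 3-[3-(3,5-dihydroxy-2,4-dimethylphenyl)-6-hydroxy-4-methyl-1-benzofuran-2-yl]propanoate | COC(=O)CCc1oc2cc(O)cc(C)c2c1-c1cc(O)c(C)c(O)c1C | target

**Step count and risk**
Total step count: 4. Longest linear sequence: 4 steps (1 → 5 → 9 → 13 → 15).

Steps most likely to fail, in order of risk:

Step 3. The carbene may be alkylated irreversibly by 11, the enaminol may react at oxygen, and 10 may undergo aldol self-condensation. The fallback sets out from 9 by way of chloride 11 and comes back at 13. It replaces the catalytic carbene by a stoichiometric nitronate as the acyl anion equivalent. Methyl 4-nitrobutanoate is deprotonated (NaH, DMF, 0 °C) to sodium 4-methoxy-4-oxobutane-1-nitronate F1. Chloride 11 is added at −20 °C → rt, and SN1 capture at carbon gives methyl 5-(2,4-dimethoxy-6-methylphenyl)-5-(3,5-dimethoxy-2,4-dimethylphenyl)-4-nitropentanoate F2. A reductive Nef reaction (NaOMe, MeOH, then aqueous TiCl3/NH4OAc, 0 °C → rt) converts F2 into ketone 13.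

Step 1. The lithiation site lies between two substituents, and incomplete lithiation or attack on the methoxy groups would lower the yield. The fallback sets out from 1 and comes back at 5. Electrophilic bromination (NBS, MeCN, rt) at the only free ring position gives 2-bromo-3,5-dimethoxy-4-methylbenzaldehyde F3. Suzuki–Miyaura methylation (trimethylboroxine, Pd(PPh3)4, K2CO3, dioxane, 100 °C) then gives 5.

Step 4. The methyl ester may be partly cleaved by BBr3, or the electron-rich product may suffer under the strong Lewis acid. The fallback sets out from 13 and comes back at 15. Nucleophilic demethylation (EtSNa, 12 equiv, DMF, 120 °C) removes the four aryl methyl groups and the ester methyl by SN2 attack at methyl. Acidification (aq. HCl) gives 5-(2,4-dihydroxy-6-methylphenyl)-5-(3,5-dihydroxy-2,4-dimethylphenyl)-4-oxopentanoic acid F4. Warming F4 in the acid (cat. TsOH, toluene, 80 °C if needed) cyclodehydrates it to 3-[3-(3,5-dihydroxy-2,4-dimethylphenyl)-6-hydroxy-4-methyl-1-benzofuran-2-yl]propanoic acid F5. Fischer esterification (MeOH, cat. H2SO4, 65 °C), which leaves the phenols untouched, returns 15.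

**Further compounds**
F1 | step 3 | sodium 4-methoxy-4-oxobutane-1-nitronate | COC(=O)CCC=[N+]([O-])[O-].[Na+]
F2 | step 3 | methyl 5-(2,4-dimethoxy-6-methylphenyl)-5-(3,5-dimethoxy-2,4-dimethylphenyl)-4-nitropentanoate | COC(=O)CCC([N+](=O)[O-])C(c1c(C)cc(OC)cc1OC)c1cc(OC)c(C)c(OC)c1C
F3 | step 1 | 2-bromo-3,5-dimethoxy-4-methylbenzaldehyde | COc1cc(C=O)c(Br)c(OC)c1C
F4 | step 4 | 5-(2,4-dihydroxy-6-methylphenyl)-5-(3,5-dihydroxy-2,4-dimethylphenyl)-4-oxopentanoic acid | OC(=O)CCC(=O)C(c1c(C)cc(O)cc1O)c1cc(O)c(C)c(O)c1C
F5 | step 4 | 3-[3-(3,5-dihydroxy-2,4-dimethylphenyl)-6-hydroxy-4-methyl-1-benzofuran-2-yl]propanoic acid | OC(=O)CCc1oc2cc(O)cc(C)c2c1-c1cc(O)c(C)c(O)c1C
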